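All constants are invented; the flask was simulated.

Whatever starting material the protic impurity leaves over has to divide between ring and open dimer, and the proportion of that division is the question in each flask.

    starting material → ring (k1 = 0.301 /h, Ea1 = 85.0 kJ/mol)
    2 starting material → open dimer (k2 = 0.344 /M/h, Ea2 = 61.0 kJ/mol)
    crystals ⇌ ring, rate k3*(cs3 - [ring]) while solid is left; crystals form when [ring] > cs3 (cs3 = 0.075 M, k3 = 24.3 /h)
    starting material + protic impurity → quenched substrate (k4 = 1.51 /M/h, Ea4 = 56.0 kJ/mol)
    (constants at −20 °C)

| setting | eta | zeta | delta |
|---|---|---|---|
| starting material | 1.6 M | 1.6 M | 1.6 M |
| protic impurity | 0.800 M | 0.800 M | 0.800 M |
| temperature | −35 °C | −20 °C | −5 °C |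
| time | 2.5 d | 2.5 d | 2.5 d |

- percent here means starting material units held: one open dimer counts as two
- what is said of ring includes crystals
- two of one species on the left: rate k times its square, two consumed each time
- crystals is a solid; its amount is given per volume of the solution
- all constants are for −20 °C and move with temperature by the activation energies

- the flask that comes out highest in share of ring in all that became ring or open dimer, or "all alike" when all lie within 1.5 percentage points (eta / zeta / delta / all alike)
- share of ring in all that became ring or open dimer, eta
- share of ring in all that became ring or open dimer, zeta
- share of ring in all that became ring or open dimer, delta

Let ring closure run by itself first: every unit of starting material becomes ring, and the share, the selectivity, is 100%.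

Now add the dimer step. Two drains pull on starting material: closure with time constant 1/k(ring), and dimerisation with time constant 1/(2 k(dimer) c(starting material)), which shortens as the concentration rises. At zeta's temperature, k(ring)/(2 k(dimer)) = 0.438 M is the crossover concentration c×, the level of starting material at which both drains take it equally. Of each slice that becomes ring or open dimer at concentration c, the share c×/(c× + c) is ring. Averaged over the fall from the charge c(charge) to zero, this gives S = (c×/c(charge)) ln(1 + c(charge)/c×). The activation energy of closure is greater than that of dimerisation by 24.0 kJ/mol, so c× grows on warming: 0.213 M in eta and 0.828 M in delta.

Then add the rest. Crystals count as ring and return nothing to starting material, so the reckoning leaves them out. The protic impurity has the smaller charge, half of the starting material, and its balance loses k(quench) c(starting material) c(protic impurity). That loss leaves the split between ring and open dimer at a given c unchanged and alters how fast c falls. In zeta the quench takes 46.3% of the flow of starting material at the start. If that fraction held in zeta down to 0.800 M of starting material, 0.430 M of protic impurity would remain, and the quench would still take 43.2%. In zeta the early fraction is more than the later one by 3 percentage points, so this reckoning keeps S as it stands for eta, zeta and delta alike, as an estimate that is perhaps slightly low. Ring closure in eta has a time constant of 42.3 h, shorter than the run of 60 h, yet a tail of starting material may remain there.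

My reckoning gives 28.5% for eta, 42.1% for zeta and 55.7% for delta, with delta highest.

The forecast, with different figures from these, gives 15.1%, 24.9% and 36.4% and names delta, starting from “Ring closure has the highest activation energy and is first order”.

The simulation gives 29.3% for eta, 43.0% for zeta and 56.1% for delta, with delta highest. Zeta ends with 0% of its starting material and 14% of its protic impurity left. A neighbour of delta, charged with 2.7 M of starting material at the same temperature, keeps c× at 0.828 M, and S then reads 44.5%; the share of ring in that neighbour flask ended at 45.3%.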